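Kazinol D is treated as a flavan whose O–Cγ bond has been cut: ring A carries its C2 hydroxyl ortho to the propane chain (Cα on ring A, Cβ, Cγ on chroman C6), and chroman C6 is para to the ring oxygen O1. The chain is therefore made by an inverse-demand hetero-Diels–Alder reaction of a ring-A o-quinone methide with a 6-vinylchroman; one operation forms Cα–Cβ and a temporary O–Cγ bond, regiospecifically and without touching the prenyl or 1,1-dimethylallyl alkenes. The precursors are a 4-O-benzyl-5-(1,1-dimethylallyl)salicyl alcohol and 8-benzyloxy-2,2-dimethyl-5-prenyl-6-vinylchroman. Lithium in ammonia then cuts the benzylic O–Cγ bond and both benzyl ethers at once.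

Key step: step 13

Remark on the chemistry: kazinol D has no stereocentre and no stereogenic double bond, so the compound asked for is the one achiral molecule. The only stereocentre made on the route (C2 of flavan 23) is formed racemic and is removed in step 14. Ring A is numbered as in its benzaldehyde precursors (C1 carries the future Cα, C2 and C4 the oxygens, C5 the 1,1-dimethylallyl group); ring B carries chroman numbering.

**Ring A (steps 1–5)**

Step 1
Reactants: 1 2,4-dihydroxybenzaldehyde; 2 prenyl bromide (1-bromo-3-methylbut-2-ene)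
Product: 3 2-hydroxy-4-[(3-methylbut-2-en-1-yl)oxy]benzaldehyde
Conditions: K2CO3 (1.05 equiv), acetone, reflux
Reagents that add atoms: none
Why: Williamson ether synthesis; the 2-OH is held in a hydrogen bond to the formyl oxygen, so the free and more acidic 4-OH should be alkylated selectively with one equivalent of base.

Step 2
Reactants: 3 2-hydroxy-4-[(3-methylbut-2-en-1-yl)oxy]benzaldehyde
Product: 4 4-[(3-methylbut-2-en-1-yl)oxy]-2-[(triisopropylsilyl)oxy]benzaldehyde
Conditions: TIPSCl, imidazole, DMF, rt
Reagents that add atoms: triisopropylsilyl chloride, CC(C)[Si](Cl)(C(C)C)C(C)C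
Why: Silyl ether formation on the phenol; capping O2 breaks the OH···O=C chelate that would otherwise steer the coming Claisen shift to C3, and the bulky, electron-releasing silyloxy group shields C3.

Step 3
Reactants: 4 4-[(3-methylbut-2-en-1-yl)oxy]-2-[(triisopropylsilyl)oxy]benzaldehyde
Product: 6 4-hydroxy-5-(2-methylbut-3-en-2-yl)-2-[(triisopropylsilyl)oxy]benzaldehyde, via 3-(2-methylbut-3-en-2-yl)-4-oxo-6-[(triisopropylsilyl)oxy]cyclohexa-1,5-diene-1-carbaldehyde 5 (not isolated)
Conditions: PhNEt2, 190 °C (sealed tube)
Reagents that add atoms: none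
Why: Aromatic Claisen rearrangement of the aryl prenyl ether ([3,3] shift with allyl inversion, then tautomerisation of dienone 5); C3 lies between two oxygen substituents, one of them the bulky OTIPS, so the new quaternary carbon should form at C5, as is known for 2-alkoxy-4-prenyloxybenzaldehydes.

Step 4
Reactants: 6 4-hydroxy-5-(2-methylbut-3-en-2-yl)-2-[(triisopropylsilyl)oxy]benzaldehyde
Product: 7 4-(benzyloxy)-5-(2-methylbut-3-en-2-yl)-2-[(triisopropylsilyl)oxy]benzaldehyde
Conditions: BnBr (1.1 equiv), K2CO3, Bu4NI (cat.), acetone, reflux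
Reagents that add atoms: benzyl bromide, BrCc1ccccc1
Why: Williamson benzylation of the only free phenol, which the para formyl group makes acidic; the benzyl ether is chosen because it withstands the hot key step and is removed by the same dissolving metal that opens the flavan, and any silyl loss here would only give 8, which step 5 makes anyway.

Step 5
Reactants: 7 4-(benzyloxy)-5-(2-methylbut-3-en-2-yl)-2-[(triisopropylsilyl)oxy]benzaldehyde
Product: 9 5-(benzyloxy)-2-(hydroxymethyl)-4-(2-methylbut-3-en-2-yl)phenol (4-O-benzyl-5-(1,1-dimethylallyl)salicyl alcohol), via 4-(benzyloxy)-2-hydroxy-5-(2-methylbut-3-en-2-yl)benzaldehyde 8 (not isolated)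
Conditions: TBAF, THF, 0 °C; then NaBH4, MeOH, 0 °C; aq. NH4Cl work-up (no acid)
Reagents that add atoms: none
Why: Fluoride desilylation followed in the same flask by borohydride reduction of the aldehyde; the silyl group is removed first so that it cannot shift onto the new benzylic alkoxide, and NaBH4 touches neither the alkene nor the benzyl ether.

**Ring B (steps 6–12)**

Step 6
Reactants: 10 3,4-dihydroxybenzaldehyde; 11 3-chloro-3-methylbut-1-yne
Product: 12 3-hydroxy-4-[(2-methylbut-3-yn-2-yl)oxy]benzaldehyde
Conditions: K2CO3 (1.1 equiv), KI (cat.), DMF, 60 °C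
Reagents that add atoms: none
Why: Williamson-type O-propargylation; one equivalent of carbonate forms the phenoxide of the more acidic 4-OH (para to CHO), the known site of mono-alkylation of this catechol aldehyde, and it captures the tertiary propargylic chloride.

Step 7
Reactants: 12 3-hydroxy-4-[(2-methylbut-3-yn-2-yl)oxy]benzaldehyde
Product: 15 8-hydroxy-2,2-dimethyl-2H-chromene-6-carbaldehyde, via 3,4-dihydroxy-5-(3-methylbuta-1,2-dien-1-yl)benzaldehyde 13 (not isolated), via 5-hydroxy-3-(3-methylbut-2-en-1-ylidene)-4-oxocyclohexa-1,5-diene-1-carbaldehyde 14 (not isolated)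
Conditions: 1,2-dichlorobenzene, 180 °C
Reagents that add atoms: none
Why: Aryl propargyl ether Claisen rearrangement to the only free ortho position, tautomerisation to allenylphenol 13, 1,5-hydrogen shift to quinone methide 14 and oxa-6π electrocyclisation, the standard thermal route to 2,2-dimethyl-2H-chromenes.

Step 8
Reactants: 15 8-hydroxy-2,2-dimethyl-2H-chromene-6-carbaldehyde
Product: 16 8-hydroxy-2,2-dimethylchroman-6-carbaldehyde (8-hydroxy-2,2-dimethyl-3,4-dihydro-2H-chromene-6-carbaldehyde)
Conditions: H2 (1 atm), 10% Pd/C, EtOAc, rt, stopped after one equivalent of H2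
Reagents that add atoms: none
Why: Catalytic hydrogenation of the cis-disubstituted styrenic C3=C4 bond, which is reduced much faster than the electron-rich aryl aldehyde; it is placed here, before any benzyl ether, aryl bromide or side-chain alkene is present.

Step 9
Reactants: 16 8-hydroxy-2,2-dimethylchroman-6-carbaldehyde
Product: 17 8-(benzyloxy)-2,2-dimethylchroman-6-carbaldehyde
Conditions: BnBr, K2CO3, DMF, rt
Reagents that add atoms: benzyl bromide, BrCc1ccccc1
Why: Williamson benzylation of the only phenol; the ether matches the protecting group on ring A and, unlike a free OH, directs the next bromination para.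

Step 10
Reactants: 17 8-(benzyloxy)-2,2-dimethylchroman-6-carbaldehyde
Product: 18 8-(benzyloxy)-5-bromo-2,2-dimethylchroman-6-carbaldehyde
Conditions: Br2, NaOAc, AcOH, rt
Reagents that add atoms: bromine, BrBr
Why: Electrophilic aromatic bromination; O1 has no free ortho or para position, so the C8 benzyloxy group directs and should send bromine para to C5 (also ortho to the ring alkyl) and not to C7 between OBn and CHO, as in the known para-bromination of 3,4-dialkoxybenzaldehydes.

Step 11
Reactants: 18 8-(benzyloxy)-5-bromo-2,2-dimethylchroman-6-carbaldehyde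
Product: 19 8-(benzyloxy)-5-bromo-6-ethenyl-2,2-dimethylchroman
Conditions: Ph3PCH3Br, KOtBu, THF, 0 °C to rt
Reagents that add atoms: methyltriphenylphosphonium bromide, C[P+](c1ccccc1)(c1ccccc1)c1ccccc1.[Br-]
Why: Wittig methylenation of the aryl aldehyde with a non-stabilised ylide, which tolerates the aryl bromide and the benzyl ether.

Step 12
Reactants: 19 8-(benzyloxy)-5-bromo-6-ethenyl-2,2-dimethylchroman; 2 prenyl bromide (1-bromo-3-methylbut-2-ene)
Product: 21 8-(benzyloxy)-6-ethenyl-2,2-dimethyl-5-(3-methylbut-2-en-1-yl)chroman, via [8-(benzyloxy)-6-ethenyl-2,2-dimethylchroman-5-yl]lithium 20 (not isolated)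
Conditions: n-BuLi, THF, −78 °C; then CuBr·SMe2 (10 mol%), 2, −78 °C to 0 °C
Reagents that add atoms: none
Why: Bromine–lithium exchange, which at −78 °C outruns addition of butyllithium to the electron-rich styrene (as in the preparation of 2-vinylphenyllithium), followed by copper-catalysed SN2 allylation of aryllithium 20 at the primary carbon of prenyl bromide.

**Union and end game (steps 13–14)**

Step 13
Reactants: 9 5-(benzyloxy)-2-(hydroxymethyl)-4-(2-methylbut-3-en-2-yl)phenol; 21 8-(benzyloxy)-6-ethenyl-2,2-dimethyl-5-(3-methylbut-2-en-1-yl)chroman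
Product: 23 rac-7-(benzyloxy)-2-[8-(benzyloxy)-2,2-dimethyl-5-(3-methylbut-2-en-1-yl)chroman-6-yl]-6-(2-methylbut-3-en-2-yl)chroman (flavan, racemic at C2), via 3-(benzyloxy)-6-methylidene-4-(2-methylbut-3-en-2-yl)cyclohexa-2,4-dien-1-one 22 (not isolated)
Conditions: 1,2-dichlorobenzene, 160 °C, BHT (cat.), 9 (2 equiv) added slowly to 21
Reagents that add atoms: none
Why: Heating 9 expels water in a 1,4-elimination to give o-quinone methide 22, an electron-poor 1-oxadiene that adds the electron-rich styrene 21 in an inverse-electron-demand hetero-Diels–Alder reaction, the known thermal route from salicyl alcohols and styrenes to flavans. The dihydropyran ring is closed by an intermolecular, concerted but asynchronous [4+2] cycloaddition (Cα–Cβ ahead of O–Cγ), not by cyclisation of a tether. Regiochemistry follows from polarity: the electrophilic methide carbon bonds to the vinyl CH2 and the oxygen to the benzylic carbon, where positive charge in the transition state is stabilised by the para oxygen O1 of the chroman. The new stereocentre at Cγ (flavan C2) is under no control and needs none, since it forms racemic and step 14 destroys it. The step needs chemoselectivity for the vinyl group over the prenyl and 1,1-dimethylallyl alkenes and over self-condensation of 9; the para-alkoxystyrene is the only conjugated and the most nucleophilic alkene, both other phenols are capped as benzyl ethers, and slow addition keeps 22 dilute in hot 21.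

Step 14
Reactants: 23 rac-7-(benzyloxy)-2-[8-(benzyloxy)-2,2-dimethyl-5-(3-methylbut-2-en-1-yl)chroman-6-yl]-6-(2-methylbut-3-en-2-yl)chroman
Product: 24 kazinol D, 4-{3-[8-hydroxy-2,2-dimethyl-5-(3-methylbut-2-en-1-yl)chroman-6-yl]propyl}-6-(2-methylbut-3-en-2-yl)benzene-1,3-diol
Conditions: Li (excess), NH3(l)/THF, −78 °C, no added alcohol; then solid NH4Cl
Reagents that add atoms: none
Why: Dissolving-metal (Birch-type) reductive cleavage of benzylic C–O bonds, the known opening of flavans to 1,3-diarylpropanes; electron transfer should cut the flavan O1–C2 bond and both O–benzyl bonds, ammonia protonates the benzylic anions, the isolated alkenes and phenoxide rings are not reduced without an alcohol, and the stereocentre vanishes as C2 becomes CH2.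

**Compound list**

1 | 2,4-dihydroxybenzaldehyde | O=Cc1ccc(O)cc1O | starting material
2 | prenyl bromide (1-bromo-3-methylbut-2-ene) | CC(C)=CCBr | starting material
3 | 2-hydroxy-4-[(3-methylbut-2-en-1-yl)oxy]benzaldehyde | O=Cc1ccc(OCC=C(C)C)cc1O | intermediate
4 | 4-[(3-methylbut-2-en-1-yl)oxy]-2-[(triisopropylsilyl)oxy]benzaldehyde | O=Cc1ccc(OCC=C(C)C)cc1O[Si](C(C)C)(C(C)C)C(C)C | intermediate
5 | 3-(2-methylbut-3-en-2-yl)-4-oxo-6-[(triisopropylsilyl)oxy]cyclohexa-1,5-diene-1-carbaldehyde (racemic Claisen dienone) | O=CC1=CC(C(C)(C)C=C)C(=O)C=C1O[Si](C(C)C)(C(C)C)C(C)C | intermediate (not isolated)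
6 | 4-hydroxy-5-(2-methylbut-3-en-2-yl)-2-[(triisopropylsilyl)oxy]benzaldehyde | O=Cc1cc(C(C)(C)C=C)c(O)cc1O[Si](C(C)C)(C(C)C)C(C)C | intermediate
7 | 4-(benzyloxy)-5-(2-methylbut-3-en-2-yl)-2-[(triisopropylsilyl)oxy]benzaldehyde | O=Cc1cc(C(C)(C)C=C)c(OCc2ccccc2)cc1O[Si](C(C)C)(C(C)C)C(C)C | intermediate
8 | 4-(benzyloxy)-2-hydroxy-5-(2-methylbut-3-en-2-yl)benzaldehyde | O=Cc1cc(C(C)(C)C=C)c(OCc2ccccc2)cc1O | intermediate (not isolated)
9 | 5-(benzyloxy)-2-(hydroxymethyl)-4-(2-methylbut-3-en-2-yl)phenol | OCc1cc(C(C)(C)C=C)c(OCc2ccccc2)cc1O | intermediate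
10 | 3,4-dihydroxybenzaldehyde | O=Cc1ccc(O)c(O)c1 | starting material
11 | 3-chloro-3-methylbut-1-yne | C#CC(C)(C)Cl | starting material
12 | 3-hydroxy-4-[(2-methylbut-3-yn-2-yl)oxy]benzaldehyde | O=Cc1ccc(OC(C)(C)C#C)c(O)c1 | intermediate
13 | 3,4-dihydroxy-5-(3-methylbuta-1,2-dien-1-yl)benzaldehyde | O=Cc1cc(O)c(O)c(C=C=C(C)C)c1 | intermediate (not isolated)
14 | 5-hydroxy-3-(3-methylbut-2-en-1-ylidene)-4-oxocyclohexa-1,5-diene-1-carbaldehyde | O=CC1=CC(=CC=C(C)C)C(=O)C(O)=C1 | intermediate (not isolated)
15 | 8-hydroxy-2,2-dimethyl-2H-chromene-6-carbaldehyde | O=Cc1cc(O)c2OC(C)(C)C=Cc2c1 | intermediate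
16 | 8-hydroxy-2,2-dimethylchroman-6-carbaldehyde | O=Cc1cc(O)c2OC(C)(C)CCc2c1 | intermediate
17 | 8-(benzyloxy)-2,2-dimethylchroman-6-carbaldehyde | O=Cc1cc(OCc3ccccc3)c2OC(C)(C)CCc2c1 | intermediate
18 | 8-(benzyloxy)-5-bromo-2,2-dimethylchroman-6-carbaldehyde | O=Cc1cc(OCc3ccccc3)c2OC(C)(C)CCc2c1Br | intermediate
19 | 8-(benzyloxy)-5-bromo-6-ethenyl-2,2-dimethylchroman | C=Cc1cc(OCc3ccccc3)c2OC(C)(C)CCc2c1Br | intermediate
20 | [8-(benzyloxy)-6-ethenyl-2,2-dimethylchroman-5-yl]lithium | C=Cc1cc(OCc3ccccc3)c2OC(C)(C)CCc2c1[Li] | intermediate (not isolated)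
21 | 8-(benzyloxy)-6-ethenyl-2,2-dimethyl-5-(3-methylbut-2-en-1-yl)chroman | C=Cc1cc(OCc3ccccc3)c2OC(C)(C)CCc2c1CC=C(C)C | intermediate
22 | 3-(benzyloxy)-6-methylidene-4-(2-methylbut-3-en-2-yl)cyclohexa-2,4-dien-1-one (o-quinone methide) | C=C1C=C(C(C)(C)C=C)C(OCc2ccccc2)=CC1=O | intermediate (not isolated)
23 | rac-7-(benzyloxy)-2-[8-(benzyloxy)-2,2-dimethyl-5-(3-methylbut-2-en-1-yl)chroman-6-yl]-6-(2-methylbut-3-en-2-yl)chroman (C2 undefined, racemic) | C=CC(C)(C)c1cc2CCC(Oc2cc1OCc1ccccc1)c1cc(OCc2ccccc2)c2OC(C)(C)CCc2c1CC=C(C)C | intermediate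
24 | kazinol D (achiral) | C=CC(C)(C)c1cc(CCCc2cc(O)c3c(c2CC=C(C)C)CCC(C)(C)O3)c(O)cc1O | target

**Step count**

Total: 14 steps. Longest linear sequence: 9 steps (steps 6–12, then 13 and 14, from 3,4-dihydroxybenzaldehyde). Ring A takes 5 steps (1–5).

**Steps most likely to fail**

Step 13 (hetero-Diels–Alder union). The quinone methide may be consumed by self-condensation with unreacted 9 (attack by its free phenol oxygen or by C3), may add to the prenyl alkene, or the styrene may polymerise at 160 °C. The fallback releases the quinone methide at ambient temperature by an anionic route instead of by thermal dehydration. It sets out from 7: borohydride reduction with the silyl ether kept (NaBH4, MeOH/THF, −20 °C) should give [4-(benzyloxy)-5-(2-methylbut-3-en-2-yl)-2-[(triisopropylsilyl)oxy]phenyl]methanol F1, and acetylation (Ac2O, pyridine, DMAP) should give [4-(benzyloxy)-5-(2-methylbut-3-en-2-yl)-2-[(triisopropylsilyl)oxy]phenyl]methyl acetate F2. Anhydrous fluoride (CsF, MeCN, rt to 50 °C) in the presence of 21 then removes the silyl group, the phenoxide expels acetate (desilylative 1,4-elimination, a known way to o-quinone methides), and 22 formed without heat should add 21. The route is rejoined at 23.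

Step 3 (Claisen rearrangement). The shift may go to C3 instead of C5, the prenyl group may be lost thermally, or the new phenol may react on with its own ortho side chain at 190 °C (abnormal Claisen shift or ring closure). The fallback installs the 1,1-dimethylallyl group by cross-coupling instead of by a sigmatropic shift. It sets out from 1: bromination para to the 2-OH (Br2, AcOH, rt) should give 5-bromo-2,4-dihydroxybenzaldehyde F3, and selective benzylation of the non-chelated 4-OH (BnBr, KHCO3, MeCN, 60 °C) should give 4-(benzyloxy)-5-bromo-2-hydroxybenzaldehyde F4. A γ-selective Suzuki–Miyaura coupling with 3-methylbut-2-en-1-ylboronic acid pinacol ester (Pd/biarylphosphine, K3PO4, aq. THF) then forms the quaternary benzylic carbon and comes back to the route at 8, which is reduced with NaBH4 as in the second half of step 5.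

Step 12 (prenylation of the aryllithium). Butyllithium or the aryllithium may attack the vinyl group and start oligomerisation, the allylation may take place at the tertiary end of prenyl bromide (SN2′), or the doubly ortho-substituted aryl metal may alkylate slowly. The fallback replaces the organolithium alkylation by a palladium-catalysed cross-coupling. It sets out from 19: Stille coupling with tributyl(3-methylbut-2-en-1-yl)stannane (Pd2(dba)3, P(t-Bu)3, CsF, dioxane, 80 °C) should give 21 directly, where the route is rejoined; no new compound is made on the way (F0).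

**Further compounds**

F1 | step 13 | [4-(benzyloxy)-5-(2-methylbut-3-en-2-yl)-2-[(triisopropylsilyl)oxy]phenyl]methanol | OCc1cc(C(C)(C)C=C)c(OCc2ccccc2)cc1O[Si](C(C)C)(C(C)C)C(C)C
F2 | step 13 | [4-(benzyloxy)-5-(2-methylbut-3-en-2-yl)-2-[(triisopropylsilyl)oxy]phenyl]methyl acetate | CC(=O)OCc1cc(C(C)(C)C=C)c(OCc2ccccc2)cc1O[Si](C(C)C)(C(C)C)C(C)C
F3 | step 3 | 5-bromo-2,4-dihydroxybenzaldehyde | O=Cc1cc(Br)c(O)cc1O
F4 | step 3 | 4-(benzyloxy)-5-bromo-2-hydroxybenzaldehyde | O=Cc1cc(Br)c(OCc2ccccc2)cc1O
F0 | step 12 | none | none
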